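The route rests on breaking the N1–C7a bond of the pyrrole ring. In the benzene ring, C7a is the only hydrogen-bearing carbon ortho to C3a, since the other ortho carbon, C4, carries bromine and C6–Br sits para. A vinyl nitrene on the carbon that becomes C2 can therefore reach only one aryl C–H. Thermolysis of methyl (Z)-2-azido-3-(2,4-dibromophenyl)acrylate expels N2 and, in one metal-free operation, forms N1–C7a, closes the five-membered ring and delivers the 4,6-dibromoindole-2-carboxylate with both aryl bromides intact. The C2 ester is then hydrolysed and exchanged, together with C3–H, for bromine.

Key step: step 2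

Remark: the target, 2,3,4,6-tetrabromo-1H-indole, is planar and has no stereogenic element, so no stereocontrol is needed and the compound is made as drawn.

Step 1
Reactants: 1 2,4-dibromobenzaldehyde; 2 methyl azidoacetate
Product: 4 methyl (Z)-2-azido-3-(2,4-dibromophenyl)acrylate, via azido aldol adduct 3 (not isolated)
Conditions: NaOMe (4 equiv), 2 (4 equiv), MeOH, −10 → 0 °C; pour onto ice-water, filter; dry cold, away from light
Reagents that add atoms: none
Why: Knoevenagel-type aldol condensation (first stage of the Hemetsberger–Knittel sequence): the ester enolate of 2 adds to the electron-poor aldehyde to give aldol 3, and E1cB loss of hydroxide gives the conjugated Z-alkene (aryl trans to the ester), while the low temperature should keep base-induced N2 loss from the azido ester and SNAr at the C–Br bonds from competing.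

Step 2
Reactants: 4 methyl (Z)-2-azido-3-(2,4-dibromophenyl)acrylate
Product: 7 methyl 4,6-dibromo-1H-indole-2-carboxylate, via 2H-azirine ester 5 (not isolated), via 7aH-indole ester 6 (not isolated)
Conditions: xylenes, reflux (ca. 140 °C); 4 added slowly as a dilute solution (final ≤0.1 M), N2 vented
Reagents that add atoms: none
Why: Heating expels N2 from the vinyl azide to give 2H-azirine 5, which opens reversibly to a singlet vinyl nitrene; the nitrene nitrogen bonds to the ortho aryl carbon in a 1,5-electrocyclisation to give 7aH-indole 6, and a [1,5]-hydrogen shift from C7a to N1 restores the aromatic indole. This is the Hemetsberger–Knittel indole-2-carboxylate synthesis, which is established for ortho-halogenated azidocinnamates. The one ring formed, the pyrrole, closes as a five-membered ring through the new N1–C7a bond, with C2, C3 and C3a already supplied by the acrylate and the aryl ipso carbon. No stereocentre appears in the product: the sp3 centre at C7a in 6 is transient and is erased by the hydrogen shift, and either alkene isomer of 4 would converge through azirine 5. The step needs regioselectivity between the two ortho carbons and chemoselectivity towards the C–Br bonds; the first is secured because only one ortho carbon carries hydrogen (closure at the brominated one cannot rearomatise by hydrogen shift and should be unproductive), the second because no metal, base or radical initiator is present.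

Step 3
Reactants: 7 methyl 4,6-dibromo-1H-indole-2-carboxylate
Product: 9 4,6-dibromo-1H-indole-2-carboxylic acid, via lithium carboxylate 8 (not isolated)
Conditions: LiOH·H2O (3 equiv), THF/MeOH/H2O, 40 °C; then 1 M HCl to pH 2, filter
Reagents that add atoms: lithium hydroxide, [Li+].[OH-]
Why: Saponification (BAc2 ester hydrolysis): hydroxide cleaves the methyl ester to carboxylate 8, which acid converts into the free acid, while the aryl bromides and the indole NH are inert to aqueous hydroxide at this temperature.

Step 4
Reactants: 9 4,6-dibromo-1H-indole-2-carboxylic acid
Product: 11 2,3,4,6-tetrabromo-1H-indole, via tribromo acid 10 (not isolated)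
Conditions: NBS (2.1 equiv), LiOAc (0.2 equiv), DMF, 0 °C → rt, dark
Reagents that add atoms: N-bromosuccinimide, O=C1CCC(=O)N1Br
Why: Electrophilic aromatic bromination at the nucleophilic C3 gives acid 10, and the second NBS equivalent then replaces the carboxyl group at C2 by ipso attack and loss of CO2 (Hunsdiecker-type bromodecarboxylation, as known for pyrrole- and indole-2-carboxylic acids), the benzene ring being too deactivated by its two bromines to compete.

Compound list
1 | 2,4-dibromobenzaldehyde | O=Cc1ccc(Br)cc1Br | starting material
2 | methyl azidoacetate | COC(=O)CN=[N+]=[N-] | starting material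
3 | methyl 2-azido-3-(2,4-dibromophenyl)-3-hydroxypropanoate (racemic mixture of diastereomers, present as its sodium alkoxide, not isolated) | COC(=O)C(N=[N+]=[N-])C(O)c1ccc(Br)cc1Br | intermediate
4 | methyl (Z)-2-azido-3-(2,4-dibromophenyl)acrylate (azide and aryl cis) | COC(=O)/C(N=[N+]=[N-])=C/c1ccc(Br)cc1Br | intermediate
5 | methyl 2-(2,4-dibromophenyl)-2H-azirine-3-carboxylate (racemic, not isolated) | COC(=O)C1=NC1c1ccc(Br)cc1Br | intermediate
6 | methyl 4,6-dibromo-7aH-indole-2-carboxylate (racemic, not isolated) | COC(=O)C1=NC2C=C(Br)C=C(Br)C2=C1 | intermediate
7 | methyl 4,6-dibromo-1H-indole-2-carboxylate | COC(=O)c1cc2c(Br)cc(Br)cc2[nH]1 | intermediate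
8 | lithium 4,6-dibromo-1H-indole-2-carboxylate (not isolated) | [Li+].[O-]C(=O)c1cc2c(Br)cc(Br)cc2[nH]1 | intermediate
9 | 4,6-dibromo-1H-indole-2-carboxylic acid | OC(=O)c1cc2c(Br)cc(Br)cc2[nH]1 | intermediate
10 | 3,4,6-tribromo-1H-indole-2-carboxylic acid (not isolated) | OC(=O)c1[nH]c2cc(Br)cc(Br)c2c1Br | intermediate
11 | 2,3,4,6-tetrabromo-1H-indole | Brc1cc(Br)c2c(Br)c(Br)[nH]c2c1 | target

Total step count: 4
Longest linear sequence: 4

Steps most likely to fail

Step 4. Bromination may run past two new bromines (ring bromination at C5 or C7, or oxidation of the 2-bromoindole unit), or ipso substitution at C2 may stall after C3 bromination. The fallback sets out from 9 and separates carboxyl removal from halogenation. Silver-catalysed protodecarboxylation (Ag2CO3 cat., AcOH cat., DMSO, 120 °C) should give 4,6-dibromo-1H-indole F1 without touching the aryl bromides. NBS on silica gel in CH2Cl2, one equivalent at a time, should then brominate C3 to give 3,4,6-tribromo-1H-indole F2, and then C2 through a 3-bromoindolenine and 1,2-bromine shift. The fallback comes back to the route at 11.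

Step 1. Base-induced decomposition of the azido ester may outrun the aldol addition, or the sequence may stall before dehydration. The fallback sets out from 1 and avoids the azidoacetate enolate altogether. Wittig olefination with methyl (triphenylphosphoranylidene)acetate (CH2Cl2, rt) should give methyl (E)-3-(2,4-dibromophenyl)acrylate F3. Anti addition of Br2 (CH2Cl2, rt) should give methyl (2R*,3S*)-2,3-dibromo-3-(2,4-dibromophenyl)propanoate F4. Sodium azide in DMF at room temperature should then displace the bromide next to the ester and eliminate HBr, the known route from 2,3-dibromo esters to 2-azidoalkenoates. The fallback comes back to the route at 4.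

Step 2. Intermolecular reactions of the azirine or nitrene (dimerisation, tar formation) may compete with ring closure at 140 °C, or nitrogen release may become hard to control on scale. The fallback sets out from 4 and replaces free-nitrene thermolysis by rhodium-nitrenoid C–H amination (Rh2(O2CC3F7)4 cat., toluene, 40–60 °C). The metal-bound nitrene should insert into the same ortho C–H far below the thermal threshold, and Rh(II) does not activate aryl bromides. The fallback comes back to the route at 7 and makes no new compound.

Further compounds
F1 | step 4 | 4,6-dibromo-1H-indole | Brc1cc(Br)c2cc[nH]c2c1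
F2 | step 4 | 3,4,6-tribromo-1H-indole | Brc1c[nH]c2cc(Br)cc(Br)c12
F3 | step 1 | methyl (E)-3-(2,4-dibromophenyl)acrylate | COC(=O)/C=C/c1ccc(Br)cc1Br
F4 | step 1 | methyl (2R*,3S*)-2,3-dibromo-3-(2,4-dibromophenyl)propanoate (racemic, one enantiomer drawn) | COC(=O)[C@@H](Br)[C@@H](Br)c1ccc(Br)cc1Br
F0 | step 2 | none | none
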